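I reckon these flasks by the nucleophile charged and set the free base aside.

| flask | electrophile | nucleophile | free base | remark | time |
|---|---|---|---|---|---|
| ochre | 0.10 M | 0.095 M (in portions, 4) | 0.15 M | run made earlier; portions every 5.0 h |  |
| teal | 0.10 M | 0.095 M (in portions, 4) | 0.22 M | run made earlier; portions every 5.0 h |  |
| summer | 0.10 M | 0.0950 M (in portions, 4) | 0.300 M | the portions of nucleophile follow each other after 5.0 h, the first at the start | 20 h |
| midnight | 0.10 M | 0.0950 M (in portions, 4) | 0.300 M | the portions of nucleophile follow each other after 5.0 h, the first at the start | 40 h |

- ochre (time / h: electrophile / %, side product / %, target / %): 3.00: 87.0, 2.3, 11.1; 6.00: 79.9, 0.6, 19.8; 10.0: 73.8, 0, 26.0; 12.0: 67.4, 0, 34.1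
- teal (time / h: electrophile / %, side product / %, target / %): 3.00: 90.6, 0.7, 8.7; 6.00: 80.6, 0, 19.0; 10.0: 74.0, 0, 25.6; 12.0: 64.2, 0, 34.9

(readings scatter by 1 percentage point)

- the analysis behind the earlier runs scatters by 1 percentage point, standard deviation
- what may be going on: electrophile + nucleophile -> acid set free + target; nucleophile + acid set free <-> protonated nucleophile; acid set free + free base <-> salt of the base; 2 free base -> self-condensation product; acid set free + target -> side product

* which of these there is most of at the end, counted by the electrophile in it, summer (target / electrophile / side product)
* which of these there is most of at the end, counted by the electrophile in it, midnight (target / electrophile / side product)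
* amount of the one of these that there is most of at the end, in percent of the electrophile charged, summer
* amount of the one of these that there is most of at the end, in percent of the electrophile charged, midnight

1. Free base. By hand, more free base takes up more acid set free, so target should climb with it. At 12.0 h, going from 0.15 M in ochre to 0.22 M in teal moves target from 34.1% to 34.9%, inside the scatter of 1 percentage point. In powers of ten, the order in free base, n (slope of log target against log free base), reads 0.0605. Going on to 0.300 M is then a factor of 1.02 on target, which I neglect.

2. Nucleophile. By hand, one nucleophile makes one target. At 0.950 equivalents it is the limiting reagent, so a portion is worth 23.8%. Yet at 10.0 h, as the third portion goes in, two portions have given 26.0% in ochre and 25.6% in teal. So I carry η = 0.543, the yield on nucleophile: target formed per nucleophile charged so far.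

3. Time. By hand, the hours that midnight runs on after summer's end should add target. For summer at 20 h, η gives 51.6% target against about 48.4% electrophile, so target leads narrowly, with side product reading 0% at 12.0 h in teal. Midnight gets 20.0 h more, but the runs stop at 12.0 h, so η gives no figure there. I commit to target, above summer's amount.

4. The forecast says target at 51% for summer and target at 58% for midnight, holding that “The base frees it only slowly”. Its summer figure lies beside mine; for midnight it gives a number where I give a direction.

5. Summer gives target, 53.5%, beside 45.7% electrophile. Midnight gives target, 64.5%, which is 6.5 points above the forecast.

    electrophile + nucleophile → acid set free + target (k = 0.0560 L mol⁻¹ min⁻¹)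
    nucleophile + acid set free ⇌ protonated nucleophile, settled at all times (K = 1500 L mol⁻¹)
    acid set free + free base ⇌ salt of the base (K = 2600 L mol⁻¹, k = 0.0910 L mol⁻¹ min⁻¹)
    2 free base → self-condensation product (k = 0.00260 L mol⁻¹ min⁻¹)
    acid set free + target → side product (k = 0.0160 L mol⁻¹ min⁻¹)

6. Summer's η comes to 0.564. For midnight read at 15 h, with 3 portions in, the carried η gives 38.7% and the flask stands at 40.8%, while midnight's end stands 13 points above η times the charge. The half-life of electrophile by the path to target is 2.2 h in summer with the whole charge counted as there at once, and it is longer than that, 14 h, in midnight at 6.06 h. Summer at 10.0 h holds more protonated nucleophile, 0.0151 M, than free nucleophile, 0.00501 M.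

The numbers in the tables were generated by integration with made-up constants; scatter was added.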